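**Plan**
Cuts, in retrosynthetic order: the four O–benzyl bonds and the C3–O bond (flavonol to flavone); O1–C2 of ring C (flavone to 2'-hydroxychalcone); C4a–C5 of ring A (chalcone to acylmethylpyrone); the CH2–CO bond between pyrone and cinnamoyl unit; last, the styryl C=C bond and the C–C bonds of a propionate/propionate/acetate triketide.
Enabling feature: around ring A the oxygen-bearing carbons C5, C7 and C8a alternate with the carbon-bearing C4a, C6 and C8. Ring A is therefore a folded 2,4-dimethyl-3,5,7-trioxoacyl chain, and its two branches become the C6 and C8 methyl groups.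
Forward order: ring B is bought as a 4-O-methylgallate. A 2-pyrone ring is built as a stable store of the branched triketide and joined to the cinnamoyl unit. The pyrone is then opened and refolded into carbocyclic ring A, ring C closes last by oxa-Michael addition and dehydrogenation, and the C3 hydroxyl is put onto the finished flavone.
Stereochemistry: there is none to set. The E-styryl geometry comes from the olefination and is consumed when ring C forms, and every transient sp3 centre is erased by enolisation, aromatisation or elimination.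

Key step: step 9

Remark: the target SMILES contains no stereocentre and no stereogenic double bond, so the compound is achiral and the single-enantiomer requirement is met trivially. Racemic or epimeric intermediates are written without stereodescriptors.

**Step 1**
Reactants: 1 methyl 3,5-dihydroxy-4-methoxybenzoate
Product: 2 methyl 3,5-bis(benzyloxy)-4-methoxybenzoate
Conditions: BnBr (2.3 equiv), K2CO3, DMF, 60 °C
Reagents that add atoms: benzyl bromide, BrCc1ccccc1
Why: Williamson etherification of the two equivalent phenols should proceed cleanly, and benzyl is chosen because it withstands hydride, amide bases, methoxide, iodine–DMSO and dioxirane and is removed under neutral conditions at the end.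

**Step 2**
Reactants: 2 methyl 3,5-bis(benzyloxy)-4-methoxybenzoate
Product: 3 [3,5-bis(benzyloxy)-4-methoxyphenyl]methanol
Conditions: LiAlH4, THF, 0 °C to rt; aq. NaOH work-up
Reagents that add atoms: none
Why: Hydride reduction of an aromatic ester to the benzylic alcohol is routine and leaves aryl benzyl and methyl ethers untouched.

**Step 3**
Reactants: 3 [3,5-bis(benzyloxy)-4-methoxyphenyl]methanol
Product: 4 3,5-bis(benzyloxy)-4-methoxybenzaldehyde
Conditions: activated MnO2, CH2Cl2, rt
Reagents that add atoms: none
Why: Activated manganese dioxide oxidises benzylic alcohols selectively and stops at the aldehyde.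

**Step 4**
Reactants: 4 3,5-bis(benzyloxy)-4-methoxybenzaldehyde; 5 diethyl {2-[methoxy(methyl)amino]-2-oxoethyl}phosphonate
Product: 6 (E)-3-[3,5-bis(benzyloxy)-4-methoxyphenyl]-N-methoxy-N-methylprop-2-enamide
Conditions: NaH, THF, 0 °C to rt; dil. HCl work-up
Reagents that add atoms: none
Why: Horner–Wadsworth–Emmons olefination with a stabilised amide phosphonate is reliably E-selective with aromatic aldehydes and delivers the cinnamoyl unit directly at the Weinreb amide level needed for a single acyl transfer.

**Step 5**
Reactants: 7 ethyl propanoate (two molecules)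
Product: 8 ethyl 2-methyl-3-oxopentanoate (racemic, configurationally labile)
Conditions: NaH (0.55 equiv), cat. EtOH, THF, reflux; dil. HCl work-up
Reagents that add atoms: none
Why: Claisen self-condensation of a simple ester is pulled to completion by irreversible deprotonation of the β-keto ester formed, and the new stereocentre is labile and irrelevant.

**Step 6**
Reactants: 8 ethyl 2-methyl-3-oxopentanoate; 9 N-methoxy-N-methylacetamide
Product: 10 ethyl 2,4-dimethyl-3,5-dioxohexanoate (mixture of diastereomers and enol forms)
Conditions: LDA (2.2 equiv), THF, −78 to 0 °C; then 9, −78 to 0 °C; dil. HCl work-up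
Reagents that add atoms: none
Why: In this γ-acylation of a β-keto ester dianion the carbanion generated last at C4 is the more nucleophilic site, and the chelated tetrahedral adduct of the Weinreb amide survives until the quench, which prevents both over-addition and proton transfer from the more acidic product.

**Step 7**
Reactants: 10 ethyl 2,4-dimethyl-3,5-dioxohexanoate
Product: 11 4-hydroxy-3,5,6-trimethyl-2H-pyran-2-one
Conditions: DBU, toluene, reflux; dil. HCl work-up
Reagents that add atoms: none
Why: Base-mediated enol lactonisation, in which the C5 enolate oxygen displaces ethoxide from the ester in a 6-exo-trig closure, gives the conjugated 4-hydroxy-2-pyrone and removes both stereocentres of 10.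

**Step 8**
Reactants: 11 4-hydroxy-3,5,6-trimethyl-2H-pyran-2-one; 6 (E)-3-[3,5-bis(benzyloxy)-4-methoxyphenyl]-N-methoxy-N-methylprop-2-enamide
Product: 12 6-{(E)-4-[3,5-bis(benzyloxy)-4-methoxyphenyl]-2-oxobut-3-en-1-yl}-4-hydroxy-3,5-dimethyl-2H-pyran-2-one
Conditions: 11 (1.2 equiv), LDA (2.5 equiv), THF–DMPU, −78 °C; then 6, −78 to 0 °C; dil. HCl work-up
Reagents that add atoms: none
Why: In this acylation of a 4-hydroxy-6-methyl-2-pyrone dianion only the C6 methyl group is vinylogously activated by the C2 and C4 carbonyl systems once the hydroxyl proton is gone, so the second deprotonation and the C–C bond formation occur there, while the Weinreb amide favours carbonyl over conjugate addition and releases the acidic methylene only on work-up.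

**Step 9**
Reactants: 12 6-{(E)-4-[3,5-bis(benzyloxy)-4-methoxyphenyl]-2-oxobut-3-en-1-yl}-4-hydroxy-3,5-dimethyl-2H-pyran-2-one
Product: 14 (E)-3,5-bis(benzyloxy)-2',4',6'-trihydroxy-4-methoxy-3',5'-dimethylchalcone, via open-chain methyl trioxo ester 13 (not isolated)
Conditions: Mg(OMe)2 (commercial solution, 6 equiv), MeOH, reflux, Ar; then 1 M HCl, 0 °C
Reagents that add atoms: none
Why: Methoxide, helped by Mg2+ bound to the pyrone oxygens, opens the lactone at its carbonyl carbon to the magnesium-chelated enolate of 13, because a direct attack of the side-chain carbanion across the intact planar pyrone would need a bicyclo[3.1.1] bridge and is ruled out. In the chain numbering of 13 the C6 methylene between the C5 and C7 carbonyls is the most acidic carbon; it adds to the C1 ester carbonyl, methoxide leaves, and the cyclohexane-1,3,5-trione tautomerises irreversibly to the phloroglucinol ring of 14, which creates the C4a–C5 bond of the target (indistinguishable from C4a–C8a while ring A is still symmetric). The closest known reaction type is the biomimetic Claisen (Dieckmann-type) cyclisation of 3,5,7-trioxo esters and of 6-acylmethyl-4-hydroxy-2-pyrones to acylphloroglucinols under magnesium methoxide or hydroxide. The one ring closes 6-exo-trig at the ester carbonyl, a mode allowed for both the enolendo (C5 enolate) and the enolexo (C7 enolate) form of the nucleophile, no stereocentre is created, and the two epimerisable centres of 13 vanish on aromatisation. Claisen folding must beat aldol folding (C2 onto C7) and carbon or oxygen conjugate addition to the styryl ketone: the C2 methyl group makes the aldol product a quaternary β-hydroxy ketone that cannot aromatise and reverts by retro-aldol, magnesium chelation holds C5/C7 as an enolate so that C7 is a poor electrophile, and the Michael adducts are reversible, so all equilibria should drain into the aromatic product. The E-alkene, the aryl methyl ether and the benzyl ethers are inert to methoxide.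

**Step 10**
Reactants: 14 (E)-3,5-bis(benzyloxy)-2',4',6'-trihydroxy-4-methoxy-3',5'-dimethylchalcone
Product: 16 2-[3,5-bis(benzyloxy)-4-methoxyphenyl]-5,7-dihydroxy-6,8-dimethyl-4H-chromen-4-one, via flavanone 15 (not isolated)
Conditions: I2 (10 mol %), DMSO, 120 °C
Reagents that add atoms: none
Why: In this iodine–DMSO oxidative cyclisation of a 2'-hydroxychalcone, reversible 6-endo-trig oxa-Michael closure by either of the two equivalent ortho-phenols gives flavanone 15, whose α-iodination and loss of HI install the C2=C3 bond while DMSO reoxidises HI, and the usual side reaction of nuclear iodination finds no free site because C6 and C8 carry methyl groups.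

**Step 11**
Reactants: 16 2-[3,5-bis(benzyloxy)-4-methoxyphenyl]-5,7-dihydroxy-6,8-dimethyl-4H-chromen-4-one
Product: 17 5,7-bis(benzyloxy)-2-[3,5-bis(benzyloxy)-4-methoxyphenyl]-6,8-dimethyl-4H-chromen-4-one
Conditions: BnBr (4 equiv), K2CO3, cat. n-Bu4NI, DMF, 80 °C
Reagents that add atoms: benzyl bromide, BrCc1ccccc1
Why: Williamson etherification in a polar aprotic medium favours O-alkylation, heat and iodide catalysis overcome the hydrogen-bonded 5-OH, and masking both phenols shields the electron-rich ring A from the oxidant of the next step.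

**Step 12**
Reactants: 17 5,7-bis(benzyloxy)-2-[3,5-bis(benzyloxy)-4-methoxyphenyl]-6,8-dimethyl-4H-chromen-4-one
Product: 19 5,7-bis(benzyloxy)-2-[3,5-bis(benzyloxy)-4-methoxyphenyl]-3-hydroxy-6,8-dimethyl-4H-chromen-4-one, via flavone 2,3-epoxide 18 (not isolated)
Conditions: DMDO (acetone solution, 3 equiv), CH2Cl2, 0 °C to rt; then cat. p-TsOH, CH2Cl2, rt
Reagents that add atoms: dimethyldioxirane, CC1(C)OO1
Why: Dioxirane epoxidation of the C2=C3 enol-ether bond of a fully O-protected flavone gives the racemic epoxide 18, which under acid opens at the oxygen- and aryl-stabilised C2 and loses H3 to give the 3-hydroxyflavone, a known flavone-to-flavonol oxidation.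

**Step 13**
Reactants: 19 5,7-bis(benzyloxy)-2-[3,5-bis(benzyloxy)-4-methoxyphenyl]-3-hydroxy-6,8-dimethyl-4H-chromen-4-one
Product: 20 6,8-di-C-methylmyricetin 4'-methyl ether (3,5,7-trihydroxy-2-(3,5-dihydroxy-4-methoxyphenyl)-6,8-dimethyl-4H-chromen-4-one)
Conditions: H2 (1 atm), 10 % Pd/C, THF–MeOH, rt
Reagents that add atoms: none
Why: Catalytic hydrogenolysis cleaves all four benzyl ethers in one operation and leaves the aryl methyl ether and the conjugated C2=C3 bond of the flavonol intact.

**Compound list**
1 | methyl 3,5-dihydroxy-4-methoxybenzoate | COC(=O)c1cc(O)c(OC)c(O)c1 | starting material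
2 | methyl 3,5-bis(benzyloxy)-4-methoxybenzoate | COC(=O)c1cc(OCc2ccccc2)c(OC)c(OCc2ccccc2)c1 | intermediate
3 | [3,5-bis(benzyloxy)-4-methoxyphenyl]methanol | COc1c(OCc2ccccc2)cc(CO)cc1OCc1ccccc1 | intermediate
4 | 3,5-bis(benzyloxy)-4-methoxybenzaldehyde | COc1c(OCc2ccccc2)cc(C=O)cc1OCc1ccccc1 | intermediate
5 | diethyl {2-[methoxy(methyl)amino]-2-oxoethyl}phosphonate | CCOP(=O)(CC(=O)N(C)OC)OCC | starting material
6 | (E)-3-[3,5-bis(benzyloxy)-4-methoxyphenyl]-N-methoxy-N-methylprop-2-enamide | COc1c(OCc2ccccc2)cc(/C=C/C(=O)N(C)OC)cc1OCc1ccccc1 | intermediate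
7 | ethyl propanoate | CCC(=O)OCC | starting material
8 | ethyl 2-methyl-3-oxopentanoate (racemic) | CCC(=O)C(C)C(=O)OCC | intermediate
9 | N-methoxy-N-methylacetamide | CC(=O)N(C)OC | starting material
10 | ethyl 2,4-dimethyl-3,5-dioxohexanoate (stereoisomer and tautomer mixture) | CCOC(=O)C(C)C(=O)C(C)C(C)=O | intermediate
11 | 4-hydroxy-3,5,6-trimethyl-2H-pyran-2-one | Cc1oc(=O)c(C)c(O)c1C | intermediate
12 | 6-{(E)-4-[3,5-bis(benzyloxy)-4-methoxyphenyl]-2-oxobut-3-en-1-yl}-4-hydroxy-3,5-dimethyl-2H-pyran-2-one | COc1c(OCc2ccccc2)cc(/C=C/C(=O)Cc2oc(=O)c(C)c(O)c2C)cc1OCc1ccccc1 | intermediate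
13 | methyl (E)-9-[3,5-bis(benzyloxy)-4-methoxyphenyl]-2,4-dimethyl-3,5,7-trioxonon-8-enoate (stereoisomer and tautomer mixture, not isolated) | COC(=O)C(C)C(=O)C(C)C(=O)CC(=O)/C=C/c1cc(OCc2ccccc2)c(OC)c(OCc2ccccc2)c1 | intermediate
14 | (E)-3,5-bis(benzyloxy)-2',4',6'-trihydroxy-4-methoxy-3',5'-dimethylchalcone | COc1c(OCc2ccccc2)cc(/C=C/C(=O)c2c(O)c(C)c(O)c(C)c2O)cc1OCc1ccccc1 | intermediate
15 | 2-[3,5-bis(benzyloxy)-4-methoxyphenyl]-5,7-dihydroxy-6,8-dimethylchroman-4-one (racemic flavanone, not isolated) | COc1c(OCc2ccccc2)cc(C2CC(=O)c3c(O)c(C)c(O)c(C)c3O2)cc1OCc1ccccc1 | intermediate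
16 | 2-[3,5-bis(benzyloxy)-4-methoxyphenyl]-5,7-dihydroxy-6,8-dimethyl-4H-chromen-4-one | COc1c(OCc2ccccc2)cc(-c2cc(=O)c3c(O)c(C)c(O)c(C)c3o2)cc1OCc1ccccc1 | intermediate
17 | 5,7-bis(benzyloxy)-2-[3,5-bis(benzyloxy)-4-methoxyphenyl]-6,8-dimethyl-4H-chromen-4-one | COc1c(OCc2ccccc2)cc(-c2cc(=O)c3c(OCc4ccccc4)c(C)c(OCc4ccccc4)c(C)c3o2)cc1OCc1ccccc1 | intermediate
18 | 5,7-bis(benzyloxy)-2-[3,5-bis(benzyloxy)-4-methoxyphenyl]-6,8-dimethyl-2,3-epoxychroman-4-one (racemic, cis-fused, not isolated) | COc1c(OCc2ccccc2)cc(C23OC2C(=O)c2c(OCc4ccccc4)c(C)c(OCc4ccccc4)c(C)c2O3)cc1OCc1ccccc1 | intermediate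
19 | 5,7-bis(benzyloxy)-2-[3,5-bis(benzyloxy)-4-methoxyphenyl]-3-hydroxy-6,8-dimethyl-4H-chromen-4-one | COc1c(OCc2ccccc2)cc(-c2oc3c(C)c(OCc4ccccc4)c(C)c(OCc4ccccc4)c3c(=O)c2O)cc1OCc1ccccc1 | intermediate
20 | 6,8-di-C-methylmyricetin 4'-methyl ether | COc1c(O)cc(-c2oc3c(C)c(O)c(C)c(O)c3c(=O)c2O)cc1O | target

**Step count**
Total step count: 13. Longest linear sequence: 10 steps (1–4, then 8–13) from 1. The pyrone branch (steps 5–7) is convergent.

**Steps most likely to fail**

Step 9. Methanolysis of the doubly deprotonated lactone, which is flanked by a methyl group, may be slow. Prolonged heating would then allow conjugate addition to the styryl ketone and retro-Claisen cleavage of the cinnamoyl unit to compete. Early oxa-Michael closure of the product is harmless, because step 10 passes through the flavanone anyway.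

The fallback avoids the lactone opening and enters the same Claisen folding from an open chain. It sets out from 10 and 6. Threefold deprotonation of 10 with LDA and acylation of the terminal methyl carbanion with 6 should give ethyl (E)-9-[3,5-bis(benzyloxy)-4-methoxyphenyl]-2,4-dimethyl-3,5,7-trioxonon-8-enoate F1. This free trioxo ester is cyclised with aqueous KOH or sodium methoxide at room temperature and comes back to the route at 14.

Step 8. The soft, delocalised carbanion may add to the β-carbon of the cinnamoyl acceptor instead of the carbonyl. The second deprotonation of the poorly soluble lithium pyronate may also stay incomplete.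

The fallback replaces acyl transfer by aldol addition and oxidation. It sets out from 6, which DIBAL-H at −78 °C reduces to (E)-3-[3,5-bis(benzyloxy)-4-methoxyphenyl]prop-2-enal F2. Twice-deprotonated 11 adds to this harder electrophile in the 1,2 sense to give rac-6-{(E)-4-[3,5-bis(benzyloxy)-4-methoxyphenyl]-2-hydroxybut-3-en-1-yl}-4-hydroxy-3,5-dimethyl-2H-pyran-2-one F3. Oxidation of its allylic alcohol with MnO2 returns to the route at 12.

Step 12. Oxygen transfer to the crowded, electron-poor C2=C3 bond may be sluggish. Oxidation of benzylic C–H bonds or of the electron-rich rings could then take over.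

The fallback replaces electrophilic oxidation by deprotonation and boronate oxidation. It sets out from 17, which is lithiated at C3 with LDA at −78 °C and trapped with B(OMe)3. This gives dimethyl {5,7-bis(benzyloxy)-2-[3,5-bis(benzyloxy)-4-methoxyphenyl]-6,8-dimethyl-4-oxo-4H-chromen-3-yl}boronate F4. Oxidation with H2O2/AcOH converts the C–B bond into the C–O bond and returns to the route at 19.

**Further compounds**
F1 | step 9 | ethyl (E)-9-[3,5-bis(benzyloxy)-4-methoxyphenyl]-2,4-dimethyl-3,5,7-trioxonon-8-enoate | CCOC(=O)C(C)C(=O)C(C)C(=O)CC(=O)/C=C/c1cc(OCc2ccccc2)c(OC)c(OCc2ccccc2)c1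
F2 | step 8 | (E)-3-[3,5-bis(benzyloxy)-4-methoxyphenyl]prop-2-enal | COc1c(OCc2ccccc2)cc(/C=C/C=O)cc1OCc1ccccc1
F3 | step 8 | rac-6-{(E)-4-[3,5-bis(benzyloxy)-4-methoxyphenyl]-2-hydroxybut-3-en-1-yl}-4-hydroxy-3,5-dimethyl-2H-pyran-2-one | COc1c(OCc2ccccc2)cc(/C=C/C(O)Cc2oc(=O)c(C)c(O)c2C)cc1OCc1ccccc1
F4 | step 12 | dimethyl {5,7-bis(benzyloxy)-2-[3,5-bis(benzyloxy)-4-methoxyphenyl]-6,8-dimethyl-4-oxo-4H-chromen-3-yl}boronate | COB(OC)c1c(-c2cc(OCc3ccccc3)c(OC)c(OCc3ccccc3)c2)oc2c(C)c(OCc3ccccc3)c(C)c(OCc3ccccc3)c2c1=O
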